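**Retrosynthetic overview**
1. Target 19 ⇐ catalyst-controlled reduction of the C9 ketone 18 ⇐ palladium cyclocarbonylation of ten-membered ketone 17 (C6–OH + C7–ethynyl → α-methylene lactone).
2. Ten-membered ring 17 ⇐ four-atom ring expansion of cyclohexanone 15: reductive aldol of the ynoate arm onto C9, then Grob fragmentation of the C4–C9 bond against the C5–C6 epoxide (gives both cis ring alkenes and frees C6–OH).
3. 15 ⇐ carvone-type enone 5 by deconjugative C4 alkylation, Rubottom oxidation at C8, hydroxyl-directed epoxidation, Mitsunobu angeloylation with inversion, and alkyne methoxycarbonylation.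
4. 5 ⇐ organocatalytic Michael/aldol condensation of keto ester 3 with enynal 2 (sets C7).
5. Ring order: cyclohexenone → fused cyclohexene (transient) → ten-membered carbocycle → butyrolactone.

Assumption: germacrane numbering (C1–C15, lactone carbonyl C12, ester carbon C14) is used for all intermediates, "β" is the ring face carrying the C7 alkynyl group, and the silyl and tert-butyl groups of 1, 3 and 6 are counted as protecting groups.

**Step 1**
Reactants: 1 3-(triisopropylsilyl)prop-2-ynal
Product: 2 (E)-5-(triisopropylsilyl)pent-2-en-4-ynal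
Conditions: Ph3P=CHCHO (1.05 equiv), toluene, 60 °C
Reagents that add atoms: (triphenylphosphoranylidene)acetaldehyde, O=CC=P(c1ccccc1)(c1ccccc1)c1ccccc1
Why: Wittig olefination with the stabilized formyl ylide is E-selective, and the ynal is much more electrophilic than the enal product, so a single two-carbon homologation occurs.

**Step 2**
Reactants: 2 (E)-5-(triisopropylsilyl)pent-2-en-4-ynal; 3 tert-butyl 3-oxopentanoate
Product: 5 (5S)-2-methyl-5-[(triisopropylsilyl)ethynyl]cyclohex-2-en-1-one, via Michael adduct 4 (not isolated)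
Conditions: (R)-2-[bis(3,5-bis(trifluoromethyl)phenyl)(trimethylsilyloxy)methyl]pyrrolidine (10 mol %), PhCO2H (10 mol %), toluene, 0 °C to rt; then p-TsOH·H2O (20 mol %), toluene, 80 °C
Reagents that add atoms: none
Why: Iminium-ion organocatalytic Michael addition followed by acid-promoted aldol condensation with tert-butyl ester cleavage and decarboxylation (Robinson-type annulation), in which the diarylsilyloxymethyl group of the R catalyst shields one face of the E-iminium ion so the keto ester carbon adds to C7 from the other face and gives the 5S enone.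

**Step 3**
Reactants: 5 (5S)-2-methyl-5-[(triisopropylsilyl)ethynyl]cyclohex-2-en-1-one; 6 4-iodo-1-(trimethylsilyl)but-1-yne
Product: 8 (2S,5R)-2-(but-3-yn-1-yl)-2-methyl-5-[(triisopropylsilyl)ethynyl]cyclohex-3-en-1-one, via silylalkyne 7 (not isolated)
Conditions: KOtBu (1.2 equiv), THF/t-BuOH/DMPU, 0 °C; 6, 0 °C to rt; then MeOH, K2CO3 (0.2 equiv), rt
Reagents that add atoms: none
Why: Deconjugative α-alkylation of the thermodynamic dienolate (the standard C2 alkylation of carvone-type enones) places the iodide-derived arm on C4 anti to the C7 silylethynyl group, creating the quaternary centre and moving the alkene to C5=C6, after which mild methanolysis removes only the alkynyl trimethylsilyl group.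

**Step 4**
Reactants: 8 (2S,5R)-2-(but-3-yn-1-yl)-2-methyl-5-[(triisopropylsilyl)ethynyl]cyclohex-3-en-1-one
Product: 11 (2S,5R,6R)-2-(but-3-yn-1-yl)-6-hydroxy-2-methyl-5-[(triisopropylsilyl)ethynyl]cyclohex-3-en-1-one, via silyl enol ether 9 (not isolated), via silyloxy ketone 10 (not isolated)
Conditions: TMSOTf, Et3N, CH2Cl2, 0 °C; mCPBA (1.05 equiv), CH2Cl2, −20 °C; 1 M HCl, THF, 0 °C
Reagents that add atoms: 3-chloroperoxybenzoic acid, O=C(OO)c1cccc(Cl)c1
Why: Rubottom oxidation, in which C8 is the only enolizable position and the peracid attacks the electron-rich enol ether on the face opposite the C7 alkynyl and C4 methyl groups, giving the 8α-hydroxy ketone (OH trans to the alkynyl group).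

**Step 5**
Reactants: 11 (2S,5R,6R)-2-(but-3-yn-1-yl)-6-hydroxy-2-methyl-5-[(triisopropylsilyl)ethynyl]cyclohex-3-en-1-one
Product: 12 2-(but-3-yn-1-yl)-4-hydroxy-2-methyl-5-[(triisopropylsilyl)ethynyl]-7-oxabicyclo[4.1.0]heptan-3-one (epoxide oxygen, hydroxyl and butynyl arm all α)
Conditions: VO(acac)2 (5 mol %), t-BuOOH (1.5 equiv), CH2Cl2, 0 °C to rt
Reagents that add atoms: tert-butyl hydroperoxide, CC(C)(C)OO
Why: Hydroxyl-directed vanadium-catalysed epoxidation, in which the homoallylic 8α-hydroxyl delivers the peroxide to the α face of C5=C6 (also the less hindered face), setting the C6 oxygen trans to the C7 substituent and cis to the C3 methylene as the later fragmentation requires.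

**Step 6**
Reactants: 12 the α-epoxy 8α-hydroxy ketone; 13 angelic acid
Product: 14 2-(but-3-yn-1-yl)-2-methyl-3-oxo-5-[(triisopropylsilyl)ethynyl]-7-oxabicyclo[4.1.0]heptan-4-yl (Z)-2-methylbut-2-enoate (ester oxygen now β)
Conditions: PPh3 (2 equiv), DIAD (2 equiv), toluene, 0 °C to rt
Reagents that add atoms: none
Why: Mitsunobu esterification, an SN2 displacement at the activated α-keto carbinol that inverts C8 and so installs the angelate with its final configuration (cis to the C7 substituent) without isomerizing the Z alkene of the acid.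

**Step 7**
Reactants: 14 the 8β-angelate epoxy ketone
Product: 15 methyl 5-{2-methyl-4-[(Z)-2-methylbut-2-enoyloxy]-3-oxo-5-[(triisopropylsilyl)ethynyl]-7-oxabicyclo[4.1.0]heptan-2-yl}pent-2-ynoate
Conditions: PdCl2 (5 mol %), CuCl2 (2.1 equiv), NaOAc (2.1 equiv), CO (1 atm), MeOH, rt
Reagents that add atoms: carbon monoxide, [C-]#[O+]; methanol, CO
Why: Oxidative alkoxycarbonylation of a terminal alkyne, in which the alkynylpalladium species inserts CO and is methanolysed while CuCl2 reoxidises the palladium, and the internal silyl alkyne, epoxide and esters do not react.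

**Step 8**
Reactants: 15 the ynoate epoxy ketone
Product: 17 methyl (6R,7S,8S)-8-angeloyloxy-7-ethynyl-6-hydroxy-4-methyl-9-oxocyclodeca-1(10),4-diene-10-carboxylate (germacrane numbering; both ring alkenes cis in the ring), via bicyclic silyl ether 16 (not isolated)
Conditions: Cu(OAc)2 (5 mol %), 1,2-bis(diphenylphosphino)benzene (5 mol %), PhMe2SiH (1.5 equiv), toluene, −20 to 0 °C; then TBAF (2.5 equiv), THF, −40 °C to rt; AcOH quench
Reagents that add atoms: none
Why: Proposed new method: copper hydride adds hydride to C1 of the ynoate and the resulting copper allenolate attacks the neighbouring C9 ketone through C10 (reductive aldol cyclization to a cyclohexene, trapped as the silyl ether), then fluoride frees the tertiary alkoxide, whose lone pair drives heterolysis of the C4–C9 bond into the C5–O bond of the epoxide (Grob fragmentation, a net transfer of the C9 acyl group from C4 to C10), so the six-membered ring becomes the ten-membered ring with C1=C10 cis from its cyclohexene origin, C4=C5 cis because the epoxide oxygen and the C3 methylene share one face, and C6 keeping its oxygen and configuration while the same fluoride removes the alkynyl silyl group; the closest known reactions are copper hydride reductive aldol cyclizations of alkynoates onto ketones and alkoxide- or titanium-promoted epoxy alcohol fragmentations of fused rings to medium rings.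

**Step 9**
Reactants: 17 the ten-membered hydroxy keto alkyne
Product: 18 (6R,7S,8S)-9-oxo analogue of the target (trans-fused α-methylene lactone, C8 angelate, C14 methyl ester)
Conditions: PdCl2 (5 mol %), PPh3 (10 mol %), SnCl2 (10 mol %), CO (5 atm), MeCN, 65 °C
Reagents that add atoms: carbon monoxide, [C-]#[O+]
Why: Palladium-catalysed cyclocarbonylation of a homopropargylic alcohol, in which the alkoxycarbonylpalladium formed at the only free hydroxyl adds syn across the alkyne and protonolysis gives the α-methylene-γ-butyrolactone, the trans ring fusion following from the C6 and C7 centres already in place.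

**Step 10**
Reactants: 18 the 9-oxo lactone
Product: 19 CNP0305372.1 (target)
Conditions: (R)-2-methyl-CBS-oxazaborolidine (0.3 equiv), catecholborane (1.5 equiv), toluene, −78 °C; then MeOH, pH 7 buffer
Reagents that add atoms: none
Why: Corey–Bakshi–Shibata reduction, in which the oxazaborolidine–borane complex binds the C9 carbonyl away from the bulky α-(methoxycarbonyl)alkenyl arm and delivers hydride to the Si face in a 1,2-fashion, giving the 9R alcohol cis to the C8 angelate by catalyst control.

**Compound list**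
1 | 3-(triisopropylsilyl)prop-2-ynal | O=CC#C[Si](C(C)C)(C(C)C)C(C)C | starting material
2 | (E)-5-(triisopropylsilyl)pent-2-en-4-ynal | O=C/C=C/C#C[Si](C(C)C)(C(C)C)C(C)C | intermediate
3 | tert-butyl 3-oxopentanoate | CCC(=O)CC(=O)OC(C)(C)C | starting material
4 | tert-butyl (3S)-5-oxo-2-propanoyl-3-[(triisopropylsilyl)ethynyl]pentanoate (mixture at C2; not isolated) | CCC(=O)C(C(=O)OC(C)(C)C)[C@H](CC=O)C#C[Si](C(C)C)(C(C)C)C(C)C | intermediate
5 | (5S)-2-methyl-5-[(triisopropylsilyl)ethynyl]cyclohex-2-en-1-one | CC1=CC[C@H](C#C[Si](C(C)C)(C(C)C)C(C)C)CC1=O | intermediate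
6 | 4-iodo-1-(trimethylsilyl)but-1-yne | C[Si](C)(C)C#CCCI | starting material
7 | (2S,5R)-2-methyl-5-[(triisopropylsilyl)ethynyl]-2-[4-(trimethylsilyl)but-3-yn-1-yl]cyclohex-3-en-1-one (not isolated) | O=C1C[C@@H](C#C[Si](C(C)C)(C(C)C)C(C)C)C=C[C@]1(C)CCC#C[Si](C)(C)C | intermediate
8 | (2S,5R)-2-(but-3-yn-1-yl)-2-methyl-5-[(triisopropylsilyl)ethynyl]cyclohex-3-en-1-one (butynyl arm trans to the silylethynyl group) | O=C1C[C@@H](C#C[Si](C(C)C)(C(C)C)C(C)C)C=C[C@]1(C)CCC#C | intermediate
9 | trimethylsilyl enol ether of 8 (C8=C9 enol ether; not isolated) | C[Si](C)(C)OC1=C[C@@H](C#C[Si](C(C)C)(C(C)C)C(C)C)C=C[C@]1(C)CCC#C | intermediate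
10 | O-trimethylsilyl ether of 11 (not isolated) | O=C1[C@H](O[Si](C)(C)C)[C@@H](C#C[Si](C(C)C)(C(C)C)C(C)C)C=C[C@]1(C)CCC#C | intermediate
11 | (2S,5R,6R)-2-(but-3-yn-1-yl)-6-hydroxy-2-methyl-5-[(triisopropylsilyl)ethynyl]cyclohex-3-en-1-one (8α-OH, trans to the alkynyl group) | O=C1[C@H](O)[C@@H](C#C[Si](C(C)C)(C(C)C)C(C)C)C=C[C@]1(C)CCC#C | intermediate
12 | 2-(but-3-yn-1-yl)-4-hydroxy-2-methyl-5-[(triisopropylsilyl)ethynyl]-7-oxabicyclo[4.1.0]heptan-3-one (epoxide O, OH and butynyl arm α; methyl and silylethynyl β) | O=C1[C@H](O)[C@@H](C#C[Si](C(C)C)(C(C)C)C(C)C)[C@@H]2O[C@@H]2[C@]1(C)CCC#C | intermediate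
13 | angelic acid, (Z)-2-methylbut-2-enoic acid | C/C=C(/C)C(=O)O | starting material
14 | 2-(but-3-yn-1-yl)-2-methyl-3-oxo-5-[(triisopropylsilyl)ethynyl]-7-oxabicyclo[4.1.0]heptan-4-yl (Z)-2-methylbut-2-enoate (angelate β, cis to silylethynyl) | O=C1[C@@H](OC(=O)/C(C)=C\C)[C@@H](C#C[Si](C(C)C)(C(C)C)C(C)C)[C@@H]2O[C@@H]2[C@]1(C)CCC#C | intermediate
15 | methyl 5-{2-methyl-4-[(Z)-2-methylbut-2-enoyloxy]-3-oxo-5-[(triisopropylsilyl)ethynyl]-7-oxabicyclo[4.1.0]heptan-2-yl}pent-2-ynoate (stereocentres as in 14) | O=C1[C@@H](OC(=O)/C(C)=C\C)[C@@H](C#C[Si](C(C)C)(C(C)C)C(C)C)[C@@H]2O[C@@H]2[C@]1(C)CCC#CC(=O)OC | intermediate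
16 | dimethylphenylsilyl ether of the cis-fused reductive aldol product (C9–O β, C10 on the α face; not isolated) | COC(=O)C1=CCC[C@@]2(C)[C@H]3O[C@H]3[C@H](C#C[Si](C(C)C)(C(C)C)C(C)C)[C@H](OC(=O)/C(C)=C\C)[C@@]12O[Si](C)(C)c1ccccc1 | intermediate
17 | methyl (6R,7S,8S)-8-angeloyloxy-7-ethynyl-6-hydroxy-4-methyl-9-oxocyclodeca-1(10),4-diene-10-carboxylate (germacrane numbering; may sit partly as the C6–O–C9 hemiketal) | C#C[C@H]1[C@H](O)/C=C(/C)CC/C=C(/C(=O)OC)C(=O)[C@H]1OC(=O)/C(C)=C\C | intermediate
18 | (6R,7S,8S)-9-oxo analogue of the target | C=C1C(=O)O[C@@H]2/C=C(/C)CC/C=C(/C(=O)OC)C(=O)[C@@H](OC(=O)/C(C)=C\C)[C@@H]12 | intermediate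
19 | CNP0305372.1, (6R,7S,8S,9R)-8-angeloyloxy-9-hydroxy cis,cis-germacranolide 14-methyl ester | C=C1C(=O)O[C@@H]2/C=C(/C)CC/C=C(/C(=O)OC)[C@@H](O)[C@@H](OC(=O)/C(C)=C\C)[C@@H]12 | target

**Totals**
Total step count: 10. Longest linear sequence: 10 steps (1 → 19).

**Three steps most likely to fail**

Step 8, the proposed cascade. The hindered C9 ketone may resist the aldol. The epoxide C–O bond is only roughly antiperiplanar to the C4–C9 bond. The C9 alkoxide could instead open the epoxide at C6 to an oxa-bridged ether. The fallback uses known reactions only and sets out from 15. The copper hydride reductive aldol cyclization is run alone (Cu(OAc)2, 1,2-bis(diphenylphosphino)benzene, PhMe2SiH), and the silyl ether 16 is cleaved with AcOH/THF/H2O to isolate the bicyclic epoxy alcohol F1. F1 is heated with Ti(OiPr)4 in CH2Cl2 (Lewis-acid-promoted epoxy alcohol fragmentation) to give the silylated ten-membered ketone F2. The alkynyl silyl group of F2 is removed with TBAF/AcOH at 0 °C, and the route is rejoined at 17.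

Step 6, Mitsunobu reaction of a hindered α-hydroxy ketone with a weak, hindered acid. The fallback sets out from 12. Tf2O and 2,6-lutidine in CH2Cl2 at −78 °C give the keto triflate F3. F3 is displaced with inversion by cesium angelate (13, Cs2CO3, 18-crown-6, toluene, 0 °C), and the route is rejoined at 14.

Step 9, cyclocarbonylation in the presence of the electrophilic alkylidene keto ester. The fallback sets out from 17. Markovnikov hydroiodination (NaI, TMSCl, H2O, MeCN, 0 °C) gives the vinyl iodide F4. Carbonylative lactonization of F4 (Pd(PPh3)4 cat., CO 1 atm, Et3N, MeCN, 50 °C) closes the lactone, and the route is rejoined at 18.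

**Further compounds**
F1 | step 8 | cis-fused bicyclic epoxy alcohol (free C9–OH, triisopropylsilyl alkyne retained) | COC(=O)C1=CCC[C@@]2(C)[C@H]3O[C@H]3[C@H](C#C[Si](C(C)C)(C(C)C)C(C)C)[C@H](OC(=O)/C(C)=C\C)[C@@]12O
F2 | step 8 | triisopropylsilyl alkyne analogue of 17 | CC(C)[Si](C#C[C@H]1[C@H](O)/C=C(/C)CC/C=C(/C(=O)OC)C(=O)[C@H]1OC(=O)/C(C)=C\C)(C(C)C)C(C)C
F3 | step 6 | trifluoromethanesulfonate of 12 (C8 configuration retained) | O=C1[C@H](OS(=O)(=O)C(F)(F)F)[C@@H](C#C[Si](C(C)C)(C(C)C)C(C)C)[C@@H]2O[C@@H]2[C@]1(C)CCC#C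
F4 | step 9 | 1-iodovinyl analogue of 17 (C7 bears C(I)=CH2) | C=C(I)[C@H]1[C@H](O)/C=C(/C)CC/C=C(/C(=O)OC)C(=O)[C@H]1OC(=O)/C(C)=C\C
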